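**Plan**

1. Retrosynthesis: cut first the acetate and the CH2–C(sp2) bond at the tetrasubstituted alkene (enol triflate cross-coupling), then the ring CH2–CH2 bond between the ketone-derived methylene and the allylic carbon of the nine-membered ring (dianion alkylation), then the lactone Cα–Cβ bond (carbenoid C–H insertion), the acetoacetate ester C–O bond and last the carbinol–CH2 bond (vinylogous aldol).
2. Forward: ethyl 3-methylbut-2-enoate 1 gives, through lithium dienolate 2, silyl dienolate 3, which is joined to (S)-citronellal 4 by a catalytic vinylogous Mukaiyama aldol. Acetoacetylation and diazo transfer set up the insertion that closes the γ-lactone (ring A) first; the nine-membered carbocycle (ring B) follows by intramolecular γ-alkylation; triflation, hydroxymethylation and acetylation finish the target.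
3. Enabling feature: the O-bearing lactone γ-carbon, the lactone β-carbon and the 6-methylhept-5-en-2-yl side chain are C1, C2 and C3–C8 of citronellal in unbroken order, so the lactone Cα–Cβ bond stands where an unactivated C2–H of the aldehyde was.
4. Stereochemistry: the side-chain methyl centre is bought with 4; the carbinol (lactone γ-carbon) is set by the aldol catalyst; the β-carbon is relayed from it in the insertion (trans lactone); the E ring alkene comes from the aldol; the Z tetrasubstituted alkene is enforced by the bicyclic enolate.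

Key step: step 5

Assumption: the (R,R)-configured bisphosphoramide is taken to deliver the dienolate to the Re face of the aldehyde (giving the 5S carbinol); should the sense be the opposite, its enantiomer is used.

**Route**

Step 1
Reactants: 1 ethyl 3-methylbut-2-enoate
Product: 3 tert-butyl[(1-ethoxy-3-methylbuta-1,3-dien-1-yl)oxy]dimethylsilane, via lithium dienolate 2 (not isolated)
Conditions: LDA (LiNiPr2), THF, −78 °C; TBSCl, DMPU, −78 °C → rt; distillation
Reagents that add atoms: tert-butylchlorodimethylsilane, CC(C)(C)[Si](C)(C)Cl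
Why: Kinetic γ-deprotonation of the β,β-dimethyl enoate and O-silylation of the lithium dienolate (silyl ketene acetal formation); the ketene-acetal geometry is of no consequence because the diene later reacts at its terminal CH2.

Step 2
Reactants: 4 (S)-citronellal; 3 tert-butyl[(1-ethoxy-3-methylbuta-1,3-dien-1-yl)oxy]dimethylsilane
Product: 6 ethyl (2E,5S,7S)-5-hydroxy-3,7,11-trimethyldodeca-2,10-dienoate, via trichlorosilyl ether 5 (not isolated)
Conditions: SiCl4 (1.1 equiv), (R,R)-bisphosphoramide (two N,N′-dimethyl-1,1′-binaphthyl-2,2′-diamine phosphoramide units linked by a pentane-1,5-diyl chain, 5 mol %), iPr2NEt (cat.), CH2Cl2, −72 °C; aq NaHCO3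
Reagents that add atoms: none
Why: Lewis-base-activated SiCl4 vinylogous Mukaiyama aldol in which the chiral phosphoramide-bound trichlorosilyl cation activates the aldehyde and the dienolate attacks through its γ-terminus on the Re face, setting the 5S carbinol under catalyst control (the β-methyl centre of 4 is remote) and giving the E-enoate through an open transition state; any Z isomer would lactonise and be removed.

Step 3
Reactants: 6 ethyl (2E,5S,7S)-5-hydroxy-3,7,11-trimethyldodeca-2,10-dienoate; 7 2,2,6-trimethyl-4H-1,3-dioxin-4-one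
Product: 9 ethyl (2E,5S,7S)-3,7,11-trimethyl-5-[(3-oxobutanoyl)oxy]dodeca-2,10-dienoate, via acetylketene 8 (not isolated)
Conditions: xylene, 130 °C, acetone distilled off
Reagents that add atoms: none
Why: Thermal retro-hetero-Diels–Alder of the dioxinone releases acetylketene, which is trapped by the secondary alcohol (neutral acetoacetylation that leaves the carbinol configuration and the E-enoate untouched).

Step 4
Reactants: 9 ethyl (2E,5S,7S)-3,7,11-trimethyl-5-[(3-oxobutanoyl)oxy]dodeca-2,10-dienoate
Product: 10 ethyl (2E,5S,7S)-5-[(2-diazo-3-oxobutanoyl)oxy]-3,7,11-trimethyldodeca-2,10-dienoate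
Conditions: 4-acetamidobenzenesulfonyl azide, Et3N, MeCN, 0 °C → rt
Reagents that add atoms: 4-acetamidobenzenesulfonyl azide, CC(=O)Nc1ccc(cc1)S(=O)(=O)N=[N+]=[N-]
Why: Regitz diazo transfer to the doubly activated methylene of the acetoacetate; the amine base is too weak to enolise the enoate.

Step 5
Reactants: 10 ethyl (2E,5S,7S)-5-[(2-diazo-3-oxobutanoyl)oxy]-3,7,11-trimethyldodeca-2,10-dienoate
Product: 11 ethyl (2E)-4-[(2R,3S)-4-acetyl-3-[(2S)-6-methylhept-5-en-2-yl]-5-oxooxolan-2-yl]-3-methylbut-2-enoate (trans lactone; C4 epimers equilibrating through the enol)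
Conditions: Rh2(OAc)4 (1 mol %), CH2Cl2, 40 °C, slow addition of 10
Reagents that add atoms: none
Why: Loss of N2 at the dirhodium tetraacetate (divalent rhodium) catalyst gives an electrophilic acceptor/acceptor carbenoid that inserts into a C–H bond through a concerted, hydride-transfer-like three-centre transition state; the closest known reaction is the dirhodium-carboxylate-catalysed intramolecular C–H insertion of diazoacetoacetates of secondary alcohols to α-acetyl-γ-butyrolactones. The γ-lactone (ring A) closes by 1,5-insertion: carbenoid carbon, ester carbonyl carbon, ester oxygen, carbinol carbon and the former C2 methylene of citronellal make up the five-membered ring, and the Cα–Cβ bond is the one formed. The new β-stereocentre is controlled by the adjacent carbinol centre from step 2, because both ring substituents take pseudo-equatorial positions in the envelope-like transition state and the lactone therefore forms trans; the α-centre is epimerisable and later becomes sp2. The step needs site selectivity for the citronellal methylene over the other flanking methylene, the carbinol C–H (four-membered closure), the tertiary C–H (six-membered closure) and both alkenes. The substrate secures this because the competing methylene is allylic and vinylogous to an ester and so inductively deactivated, the enoate alkene is too electron-poor for the electrophilic carbenoid, and five-membered closure outruns four- and six-membered closure. The remote trisubstituted alkene could only be reached through a macrocyclic transition state, and slow addition suppresses its bimolecular cyclopropanation.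

Step 6
Reactants: 11 ethyl (2E)-4-[(2R,3S)-4-acetyl-3-[(2S)-6-methylhept-5-en-2-yl]-5-oxooxolan-2-yl]-3-methylbut-2-enoate
Product: 13 (4S,5R)-3-acetyl-5-[(2E)-4-hydroxy-2-methylbut-2-en-1-yl]-4-[(2S)-6-methylhept-5-en-2-yl]oxolan-2-one, via sodium enolate 12 (not isolated)
Conditions: NaH (1.05 equiv), THF, 0 °C; iBu2AlH (2.5 equiv), −78 °C; aq potassium sodium tartrate, then aq NH4Cl
Reagents that add atoms: none
Why: Enolate protection: the acidic α-acetyl lactone is stored as its sodium enolate, which resists hydride, so iBu2AlH should perform only the 1,2-reduction of the conjugated ethyl ester to the E-allylic alcohol, and mild acidification returns the β-keto lactone.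

Step 7
Reactants: 13 (4S,5R)-3-acetyl-5-[(2E)-4-hydroxy-2-methylbut-2-en-1-yl]-4-[(2S)-6-methylhept-5-en-2-yl]oxolan-2-one
Product: 14 (4S,5R)-3-acetyl-5-[(2E)-4-bromo-2-methylbut-2-en-1-yl]-4-[(2S)-6-methylhept-5-en-2-yl]oxolan-2-one
Conditions: CBr4, PPh3, CH2Cl2, −20 → 0 °C
Reagents that add atoms: tetrabromomethane, BrC(Br)(Br)Br
Why: Appel bromination of the primary allylic alcohol (bromide displaces the alkoxyphosphonium at the unhindered primary carbon without allylic transposition at low temperature) under neutral conditions that spare the β-keto lactone.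

Step 8
Reactants: 14 (4S,5R)-3-acetyl-5-[(2E)-4-bromo-2-methylbut-2-en-1-yl]-4-[(2S)-6-methylhept-5-en-2-yl]oxolan-2-one
Product: 16 (5E,8R,11S)-6-methyl-11-[(2S)-6-methylhept-5-en-2-yl]-9-oxabicyclo[6.2.1]undec-5-ene-2,10-dione (C1 epimers and enol), via dilithium dianion 15 (not isolated)
Conditions: LDA (LiNiPr2, 2.3 equiv), THF, −78 → −20 °C, 14 added by syringe pump (about 2 mM final); aq NH4Cl
Reagents that add atoms: none
Why: Intramolecular γ-alkylation of a β-dicarbonyl dianion (Weiler-type dianion alkylation): the lithium-chelated dianion holds the nucleophilic terminal CH2 on the side of the lactone β-carbon, from where it should displace the primary allylic bromide in an SN2 sense to close the nine-membered ring B with the E-alkene intact; high dilution favours ring closure over oligomerisation and no stereocentre is created.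

Step 9
Reactants: 16 (5E,8R,11S)-6-methyl-11-[(2S)-6-methylhept-5-en-2-yl]-9-oxabicyclo[6.2.1]undec-5-ene-2,10-dione
Product: 18 (1Z,5E,8R,11S)-6-methyl-11-[(2S)-6-methylhept-5-en-2-yl]-10-oxo-9-oxabicyclo[6.2.1]undeca-1,5-dien-2-yl trifluoromethanesulfonate, via sodium enolate 17 (not isolated)
Conditions: NaH, THF, 0 °C; PhNTf2, 0 °C → rt; aq NH4Cl
Reagents that add atoms: N-phenylbis(trifluoromethanesulfonimide), O=S(=O)(N(c1ccccc1)S(=O)(=O)C(F)(F)F)C(F)(F)F
Why: O-triflation of the thermodynamic β-keto lactone enolate (enol triflate formation); within the nine-membered ring only the enolate with oxygen cis to the lactone carbonyl can exist, so a single Z-triflate is expected and the α-stereocentre disappears.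

Step 10
Reactants: 18 (1Z,5E,8R,11S)-6-methyl-11-[(2S)-6-methylhept-5-en-2-yl]-10-oxo-9-oxabicyclo[6.2.1]undeca-1,5-dien-2-yl trifluoromethanesulfonate
Product: 20 [(1Z,5E,8R,11S)-6-methyl-11-[(2S)-6-methylhept-5-en-2-yl]-10-oxo-9-oxabicyclo[6.2.1]undeca-1,5-dien-2-yl]methyl acetate (target), via allylic alcohol 19 (not isolated)
Conditions: Bu3SnCH2OH, Pd2(dba)3 (5 mol %), P(2-furyl)3 (20 mol %), LiCl, NMP, 45 °C; then 0 °C, Ac2O, pyridine, DMAP
Reagents that add atoms: (tributylstannyl)methanol, OC[Sn](CCCC)(CCCC)CCCC; acetic anhydride, CC(=O)OC(C)=O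
Why: Stille hydroxymethylation of the electron-poor enol triflate at zerovalent palladium with retention of alkene geometry (the α-oxygenated CH2 group transfers from tin in preference to butyl), and the primary alcohol is acetylated in the same flask (DMAP-catalysed acylation) before it can attack the neighbouring lactone carbonyl.

**Compound list**

1 | ethyl 3-methylbut-2-enoate | CCOC(=O)C=C(C)C | starting material
2 | lithium 1-ethoxy-3-methylbuta-1,3-dien-1-olate (lithium dienolate of 1) | CCOC(=CC(C)=C)O[Li] | intermediate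
3 | tert-butyl[(1-ethoxy-3-methylbuta-1,3-dien-1-yl)oxy]dimethylsilane (ketene-acetal geometry not defined) | CCOC(=CC(C)=C)O[Si](C)(C)C(C)(C)C | intermediate
4 | (S)-citronellal, (3S)-3,7-dimethyloct-6-enal | C[C@H](CC=O)CCC=C(C)C | starting material
5 | ethyl (2E,5S,7S)-3,7,11-trimethyl-5-[(trichlorosilyl)oxy]dodeca-2,10-dienoate | CCOC(=O)/C=C(C)/C[C@H](C[C@@H](C)CCC=C(C)C)O[Si](Cl)(Cl)Cl | intermediate
6 | ethyl (2E,5S,7S)-5-hydroxy-3,7,11-trimethyldodeca-2,10-dienoate | CCOC(=O)/C=C(C)/C[C@H](C[C@@H](C)CCC=C(C)C)O | intermediate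
7 | 2,2,6-trimethyl-4H-1,3-dioxin-4-one | CC1=CC(=O)OC(C)(C)O1 | starting material
8 | acetylketene (3-oxobut-1-en-1-one) | CC(=O)C=C=O | intermediate
9 | ethyl (2E,5S,7S)-3,7,11-trimethyl-5-[(3-oxobutanoyl)oxy]dodeca-2,10-dienoate | CCOC(=O)/C=C(C)/C[C@H](C[C@@H](C)CCC=C(C)C)OC(=O)CC(C)=O | intermediate
10 | ethyl (2E,5S,7S)-5-[(2-diazo-3-oxobutanoyl)oxy]-3,7,11-trimethyldodeca-2,10-dienoate | CCOC(=O)/C=C(C)/C[C@H](C[C@@H](C)CCC=C(C)C)OC(=O)C(=[N+]=[N-])C(C)=O | intermediate
11 | ethyl (2E)-4-[(2R,3S)-4-acetyl-3-[(2S)-6-methylhept-5-en-2-yl]-5-oxooxolan-2-yl]-3-methylbut-2-enoate (C4 epimers and enol) | CCOC(=O)/C=C(C)/C[C@H]1OC(=O)C(C(C)=O)[C@@H]1[C@@H](C)CCC=C(C)C | intermediate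
12 | sodium enolate of 11 | CCOC(=O)/C=C(C)/C[C@H]1OC(=O)C(=C(C)O[Na])[C@@H]1[C@@H](C)CCC=C(C)C | intermediate
13 | (4S,5R)-3-acetyl-5-[(2E)-4-hydroxy-2-methylbut-2-en-1-yl]-4-[(2S)-6-methylhept-5-en-2-yl]oxolan-2-one | OC/C=C(C)/C[C@H]1OC(=O)C(C(C)=O)[C@@H]1[C@@H](C)CCC=C(C)C | intermediate
14 | (4S,5R)-3-acetyl-5-[(2E)-4-bromo-2-methylbut-2-en-1-yl]-4-[(2S)-6-methylhept-5-en-2-yl]oxolan-2-one | BrC/C=C(C)/C[C@H]1OC(=O)C(C(C)=O)[C@@H]1[C@@H](C)CCC=C(C)C | intermediate
15 | dilithium dianion (dienediolate) of 14 | C=C(O[Li])C1=C(O[Li])O[C@H](C/C(C)=C/CBr)[C@H]1[C@@H](C)CCC=C(C)C | intermediate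
16 | (5E,8R,11S)-6-methyl-11-[(2S)-6-methylhept-5-en-2-yl]-9-oxabicyclo[6.2.1]undec-5-ene-2,10-dione (C1 epimers and enol) | O=C1CC/C=C(C)/C[C@H]2OC(=O)C1[C@@H]2[C@@H](C)CCC=C(C)C | intermediate
17 | sodium enolate of 16 | [Na]O/C1=C2\C(=O)O[C@H](C/C(C)=C/CC1)[C@H]2[C@@H](C)CCC=C(C)C | intermediate
18 | (1Z,5E,8R,11S)-6-methyl-11-[(2S)-6-methylhept-5-en-2-yl]-10-oxo-9-oxabicyclo[6.2.1]undeca-1,5-dien-2-yl trifluoromethanesulfonate | FC(F)(F)S(=O)(=O)O/C1=C2\C(=O)O[C@H](C/C(C)=C/CC1)[C@H]2[C@@H](C)CCC=C(C)C | intermediate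
19 | (1Z,5E,8R,11S)-2-(hydroxymethyl)-6-methyl-11-[(2S)-6-methylhept-5-en-2-yl]-9-oxabicyclo[6.2.1]undeca-1,5-dien-10-one | OC/C1=C2\C(=O)O[C@H](C/C(C)=C/CC1)[C@H]2[C@@H](C)CCC=C(C)C | intermediate
20 | [(1Z,5E,8R,11S)-6-methyl-11-[(2S)-6-methylhept-5-en-2-yl]-10-oxo-9-oxabicyclo[6.2.1]undeca-1,5-dien-2-yl]methyl acetate (CNP0356884.2) | CC(=O)OC/C1=C2\C(=O)O[C@H](C/C(C)=C/CC1)[C@H]2[C@@H](C)CCC=C(C)C | target

**Step count and risks**

Total: 10 steps. Longest linear sequence: 10 steps (from 1; 9 from 4).

Steps most likely to fail: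

1. Step 8 (closure of ring B). The strained closure of an E-configured nine-membered ring may lose to intermolecular alkylation, to allylic transposition (SN2′ attack that would give a seven-membered ring) or to elimination by the strongly basic dianion. Fallback, from 13, rejoining at 16: the nucleophile is softened by a temporary sulfone so that the ring can be closed with a weak base. The trianion of 13 (LDA, 3.3 equiv, THF, −78 °C) is sulfenylated with PhSSPh to (4S,5R)-5-[(2E)-4-hydroxy-2-methylbut-2-en-1-yl]-4-[(2S)-6-methylhept-5-en-2-yl]-3-[(phenylsulfanyl)acetyl]oxolan-2-one F1. H2O2 with catalytic (NH4)6Mo7O24 in EtOH at 0 °C oxidises sulfur only and gives the β-keto sulfone, the corresponding 3-[(phenylsulfonyl)acetyl]oxolan-2-one F2. Appel bromination (CBr4, PPh3) gives the allylic bromide (4S,5R)-5-[(2E)-4-bromo-2-methylbut-2-en-1-yl]-4-[(2S)-6-methylhept-5-en-2-yl]-3-[(phenylsulfonyl)acetyl]oxolan-2-one F3. Cs2CO3 in MeCN at high dilution closes the ring through the sulfone-stabilised carbanion (the tertiary lactone α-carbon cannot reach the bromide in an SN2 sense) to (5E,8R,11S)-6-methyl-11-[(2S)-6-methylhept-5-en-2-yl]-3-(phenylsulfonyl)-9-oxabicyclo[6.2.1]undec-5-ene-2,10-dione F4. SmI2 in THF/MeOH at −78 °C removes the sulfonyl group and returns 16.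

2. Step 5 (C–H insertion). The carbenoid may insert at the carbinol C–H, at the allylic methylene or at the tertiary C–H, or it may cyclopropanate the remote trisubstituted alkene, so that site selectivity and the trans relay erode. Fallback, from 10, rejoining at 11: site and diastereoselectivity are put under catalyst control with a less stabilised carbenoid and the acetyl group is added afterwards. Pyrrolidine in MeCN removes the acetyl group of 10 to give ethyl (2E,5S,7S)-5-[(diazoacetyl)oxy]-3,7,11-trimethyldodeca-2,10-dienoate F5. A chiral dirhodium carboxamidate, dirhodium tetrakis[methyl (5S)-2-oxopyrrolidine-5-carboxylate], Rh2(5S-MEPY)4, or its enantiomer, whichever is matched to the carbinol centre, in CH2Cl2 at 40 °C then directs insertion to the citronellal methylene and gives ethyl (2E)-3-methyl-4-[(2R,3R)-3-[(2S)-6-methylhept-5-en-2-yl]-5-oxooxolan-2-yl]but-2-enoate F6. C-acetylation of its lithium enolate (LiN(SiMe3)2, 2.1 equiv, THF, −78 °C, then 1-acetylimidazole) returns 11.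

3. Step 10 (hydroxymethylation and acetylation). Transfer of the sp3 carbon from tin to the hindered tetrasubstituted triflate may be slow, and the freed primary alcohol may transesterify onto the cis-disposed lactone carbonyl (ring switch to a fused butenolide) before it is acetylated. Fallback, from 18, rejoining at 20: the alcohol is never set free. Stille coupling of 18 with tributyl({[tert-butyl(dimethyl)silyl]oxy}methyl)stannane (Pd2(dba)3, P(2-furyl)3, LiCl, NMP) gives the silyl ether (1Z,5E,8R,11S)-2-({[tert-butyl(dimethyl)silyl]oxy}methyl)-6-methyl-11-[(2S)-6-methylhept-5-en-2-yl]-9-oxabicyclo[6.2.1]undeca-1,5-dien-10-one F7. The silyl group is then exchanged directly for acetyl with Ac2O and catalytic Cu(OTf)2 in CH2Cl2 at 0 °C to give 20.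

Further compounds
F1 | step 8 | (4S,5R)-5-[(2E)-4-hydroxy-2-methylbut-2-en-1-yl]-4-[(2S)-6-methylhept-5-en-2-yl]-3-[(phenylsulfanyl)acetyl]oxolan-2-one | OC/C=C(C)/C[C@H]1OC(=O)C(C(=O)CSc2ccccc2)[C@@H]1[C@@H](C)CCC=C(C)C
F2 | step 8 | (4S,5R)-5-[(2E)-4-hydroxy-2-methylbut-2-en-1-yl]-4-[(2S)-6-methylhept-5-en-2-yl]-3-[(phenylsulfonyl)acetyl]oxolan-2-one | OC/C=C(C)/C[C@H]1OC(=O)C(C(=O)CS(=O)(=O)c2ccccc2)[C@@H]1[C@@H](C)CCC=C(C)C
F3 | step 8 | (4S,5R)-5-[(2E)-4-bromo-2-methylbut-2-en-1-yl]-4-[(2S)-6-methylhept-5-en-2-yl]-3-[(phenylsulfonyl)acetyl]oxolan-2-one | BrC/C=C(C)/C[C@H]1OC(=O)C(C(=O)CS(=O)(=O)c2ccccc2)[C@@H]1[C@@H](C)CCC=C(C)C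
F4 | step 8 | (5E,8R,11S)-6-methyl-11-[(2S)-6-methylhept-5-en-2-yl]-3-(phenylsulfonyl)-9-oxabicyclo[6.2.1]undec-5-ene-2,10-dione | O=C1C(S(=O)(=O)c3ccccc3)C/C=C(C)/C[C@H]2OC(=O)C1[C@@H]2[C@@H](C)CCC=C(C)C
F5 | step 5 | ethyl (2E,5S,7S)-5-[(diazoacetyl)oxy]-3,7,11-trimethyldodeca-2,10-dienoate | CCOC(=O)/C=C(C)/C[C@H](C[C@@H](C)CCC=C(C)C)OC(=O)C=[N+]=[N-]
F6 | step 5 | ethyl (2E)-3-methyl-4-[(2R,3R)-3-[(2S)-6-methylhept-5-en-2-yl]-5-oxooxolan-2-yl]but-2-enoate | CCOC(=O)/C=C(C)/C[C@H]1OC(=O)C[C@@H]1[C@@H](C)CCC=C(C)C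
F7 | step 10 | (1Z,5E,8R,11S)-2-({[tert-butyl(dimethyl)silyl]oxy}methyl)-6-methyl-11-[(2S)-6-methylhept-5-en-2-yl]-9-oxabicyclo[6.2.1]undeca-1,5-dien-10-one | CC(C)(C)[Si](C)(C)OC/C1=C2\C(=O)O[C@H](C/C(C)=C/CC1)[C@H]2[C@@H](C)CCC=C(C)C
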